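Minutes. The meeting opened on a ratio: fitted through the origin, the target readings of the dusk run rise 1.29 times as steeply as those of the midnight run, for 1.50 times the second substrate.

all flasks: starting material 29 mM; free enzyme 0.26 µM
- midnight: second substrate 16 mM; run made earlier
- dusk: second substrate 24 mM; run made earlier
- flask: second substrate 31.9 mM

| midnight: time / h | midnight: target / % | dusk: time / h | dusk: target / % |
|---|---|---|---|
| 5.00 | 0.9 | 10.0 | 4.4 |
| 15.0 | 1.2 | 20.0 | 5.2 |
| 25.0 | 5.0 | 30.0 | 8.8 |
| 40.0 | 9.2 | 40.0 | 9.9 |

(scatter of a reading: 1 percentage point)

- apparent order in free enzyme when 50 % of the starting material are converted (percent change of the rate of making target for one percent more free enzyme charged)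
- apparent order in second substrate when 50 % of the starting material are converted (percent change of the rate of making target for one percent more second substrate charged)

- no earlier run changes the charge of free enzyme; that part of a forecast is a guess

The secretary then gave her own reckoning, solving the two ends and joining them. She supposed that the rate saturates in the second substrate concentration B: far below a concentration K_B, the rate follows B, which is order one; far above K_B, it stops responding, which is order zero. The rate law B/(K_B+B) joins these ends, with order n = K_B/(K_B+B).

The ratio of the runs gives K_B = 34.0 mM, the second substrate concentration at which the order is 0.5. She called this a loose reading, because each point is good to 1 percentage point. Assuming one second substrate is used per target, the flask holds 17.4 mM at 50 % conversion, so she committed to n = 0.661.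

The forecaster proposed 0.5 for second substrate, with a range of 0.1 to 1, and called it an extrapolation: “so this is an extrapolation”. For free enzyme the forecaster proposed 1, with a range of 0.7 to 1.2, as a guess, since no run changed that charge. The secretary accepted the enzyme figure, but her order in second substrate stands higher than the forecast's.

The flask gives an order of 0.70 in second substrate and 1.0 in free enzyme.

    starting material + free enzyme ⇌ first complex (K = 7.40 L mol⁻¹, k = 8.11 × 10⁵ L mol⁻¹ h⁻¹)
    first complex ⇌ loaded enzyme + first product (K = 0.0470 M, k = 2070 h⁻¹)
    second substrate + loaded enzyme ⇌ second complex (K = 15.0 L mol⁻¹, k = 2.08 × 10⁷ L mol⁻¹ h⁻¹)
    second complex → free enzyme + target (k = 4980 h⁻¹)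

In the flask at 40.0 h, second complex is 5.19 % of the catalyst, less than the 12.0 % in loaded enzyme. With K_B, the saturation law at the flask's charge of second substrate over the same law at the dusk charge is 1.17, which scales the dusk reading of 9.9 % at 40.0 h to an estimate of 11.6 % for the flask. The flask holds 9.90 % of target at 40.0 h.

The earlier runs and the new flask stem from a simulated flask on assumed constants; noise was put on by code.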